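**Ret­rosynthetic overview**
- The target comes from one global hydrogenation of a hexa‑O‑benzyl bichalcone. Both CH2CH2 links arise from enones and all six OH groups arise from OBn groups.
- The bichalcone comes from a Claisen–Schmidt aldol condensation of a biaryl aldehyde, which already carries the first enone, with 2,4‑bis(benzyloxy)acetophenone. This is the key fragment union.
- The biaryl aldehyde comes from a Suzuki–Miyaura coupling of a 5'‑bromochalcone with a 2‑benzyloxy‑5‑formylphenyl boronate. No enolisable ketone is present at that stage.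
- The bromochalcone comes from a first Claisen–Schmidt condensation of 5‑bromo‑2,4‑bis(benzyloxy)acetophenone with 4‑benzyloxybenzaldehyde.
- No ring is formed. All four benzene rings are bought, and the dibenzylated resacetophenone is used twice.

**Assumption:** the target (C30H26O8) has no stereocentre. Its biaryl axis carries only two ortho substituents (OH/OH) and rotates freely, so the compound is achiral and needs no enantiocontrol. The E‑alkenes and the racemic aldol carbinol centres formed on the way are all erased later.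

**Step 1**
Reactants: 1 2,4‑dihydroxyacetophenone
Product: 2 1‑[2,4‑bis(benzyloxy)phenyl]ethan‑1‑one
Conditions: BnBr (2.5 equiv), K2CO3 (3 equiv), DMF, 70 °C, 12 h
Reagents that add atoms: benzyl bromide, BrCc1ccccc1
Why: In this Williamson ether synthesis, carbonate in warm DMF deprotonates both phenols, including the H‑bonded 2‑OH, and SN2 on BnBr gives a bis‑ether that is stable to base and Pd(0) and creates no stereocentre.

**Step 2**
Reactants: 2 1‑[2,4‑bis(benzyloxy)phenyl]ethan‑1‑one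
Product: 3 1‑[2,4‑bis(benzyloxy)‑5‑bromophenyl]ethan‑1‑one
Conditions: NBS (1.05 equiv), MeCN, 0 °C to rt, dark
Reagents that add atoms: N‑bromosuccinimide, O=C1CCC(=O)N1Br
Why: In this electrophilic aromatic bromination, C5 is para to 2‑OBn and ortho to 4‑OBn while the other doubly activated site C3 is shielded between the two OBn groups, and polar, dark conditions suppress benzylic and α‑keto bromination.

**Step 3**
Reactants: 3 1‑[2,4‑bis(benzyloxy)‑5‑bromophenyl]ethan‑1‑one; 4 4‑(benzyloxy)benzaldehyde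
Product: 6 (E)‑1‑[2,4‑bis(benzyloxy)‑5‑bromophenyl]‑3‑[4‑(benzyloxy)phenyl]prop‑2‑en‑1‑one, via racemic β‑hydroxy ketone aldol adduct 5 (not isolated)
Conditions: KOH (50 % aq, 4 equiv), EtOH/THF 2:1, rt, 24 h
Reagents that add atoms: none
Why: In this Claisen–Schmidt crossed aldol condensation only 3 can enolise and only 4 is an aldehyde, so the enolate adds to 4 and the racemic carbinol 5 loses water by E1cB to give the thermodynamic E‑enone.

**Step 4**
Reactants: 7 3‑bromo‑4‑hydroxybenzaldehyde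
Product: 8 4‑(benzyloxy)‑3‑bromobenzaldehyde
Conditions: BnBr (1.2 equiv), K2CO3 (1.5 equiv), DMF, 50 °C, 6 h
Reagents that add atoms: benzyl bromide, BrCc1ccccc1
Why: In this Williamson ether synthesis the acidic para‑formyl phenol is alkylated cleanly, and the non‑enolisable aldehyde and the aryl bromide are inert.

**Step 5**
Reactants: 8 4‑(benzyloxy)‑3‑bromobenzaldehyde
Product: 9 4‑(benzyloxy)‑3‑(4,4,5,5‑tetramethyl‑1,3,2‑dioxaborolan‑2‑yl)benzaldehyde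
Conditions: B2pin2 (1.2 equiv), PdCl2(dppf) (3 mol %), KOAc (3 equiv), dioxane, 90 °C
Reagents that add atoms: bis(pinacolato)diboron, CC1(C)OB(OC1(C)C)B1OC(C)(C)C(C)(C)O1
Why: The Miyaura borylation tolerates free aldehydes, and the weak base KOAc prevents homocoupling of the boronate as it forms.

**Step 6**
Reactants: 6 (E)‑1‑[2,4‑bis(benzyloxy)‑5‑bromophenyl]‑3‑[4‑(benzyloxy)phenyl]prop‑2‑en‑1‑one; 9 4‑(benzyloxy)‑3‑(4,4,5,5‑tetramethyl‑1,3,2‑dioxaborolan‑2‑yl)benzaldehyde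
Product: 10 2',4',6‑tris(benzyloxy)‑5'‑[(E)‑3‑(4‑benzyloxyphenyl)prop‑2‑enoyl]biphenyl‑3‑carbaldehyde
Conditions: Pd(OAc)2 (3 mol %), SPhos (6 mol %), K3PO4 (2.5 equiv), toluene/H2O 10:1, 90 °C
Reagents that add atoms: none
Why: In this Suzuki–Miyaura coupling the electron‑rich SPhos ligand handles the electron‑rich, ortho‑alkoxy bromide, and because neither partner has an enolisable C–H the aldehyde and the enone survive the phosphate base.

**Step 7**
Reactants: 10 2',4',6‑tris(benzyloxy)‑5'‑[(E)‑3‑(4‑benzyloxyphenyl)prop‑2‑enoyl]biphenyl‑3‑carbaldehyde; 2 1‑[2,4‑bis(benzyloxy)phenyl]ethan‑1‑one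
Product: 12 (E)‑1‑[2,4‑bis(benzyloxy)phenyl]‑3‑{2',4',6‑tris(benzyloxy)‑5'‑[(E)‑3‑(4‑benzyloxyphenyl)prop‑2‑enoyl]biphenyl‑3‑yl}prop‑2‑en‑1‑one, via racemic β‑hydroxy ketone aldol adduct 11 (not isolated)
Conditions: 2 (1.05 equiv), KOH (50 % aq, 5 equiv), THF/EtOH 1:1, rt, 24–48 h
Reagents that add atoms: none
Why: In this Claisen–Schmidt condensation 2 is the only enolisable component and the aldehyde of 10 is far more electrophilic than its enone β‑carbon, so aldol addition gives racemic 11 and E1cB dehydration gives the second E‑enone.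

**Step 8**
Reactants: 12 (E)‑1‑[2,4‑bis(benzyloxy)phenyl]‑3‑{2',4',6‑tris(benzyloxy)‑5'‑[(E)‑3‑(4‑benzyloxyphenyl)prop‑2‑enoyl]biphenyl‑3‑yl}prop‑2‑en‑1‑one
Product: 13 1‑(2,4‑dihydroxyphenyl)‑3‑{2',4',6‑trihydroxy‑5'‑[3‑(4‑hydroxyphenyl)propanoyl]biphenyl‑3‑yl}propan‑1‑one (target)
Conditions: H2 (1 atm), 10 % Pd/C, THF/MeOH 1:1, rt, stopped after uptake of 8 equiv H2
Reagents that add atoms: none
Why: Catalytic hydrogenation saturates both enone C=C bonds and hydrogenolyses all six aryl benzyl ethers, while the resulting H‑bonded 2‑hydroxyaryl ketones resist reduction at 1 atm under neutral conditions, and no stereocentre remains.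

**Compound list**
1 | 2,4‑dihydroxyacetophenone | CC(=O)c1ccc(O)cc1O | starting material
2 | 1‑[2,4‑bis(benzyloxy)phenyl]ethan‑1‑one | CC(=O)c1ccc(OCc2ccccc2)cc1OCc1ccccc1 | intermediate
3 | 1‑[2,4‑bis(benzyloxy)‑5‑bromophenyl]ethan‑1‑one | CC(=O)c1cc(Br)c(OCc2ccccc2)cc1OCc1ccccc1 | intermediate
4 | 4‑(benzyloxy)benzaldehyde | O=Cc1ccc(OCc2ccccc2)cc1 | starting material
5 | 1‑[2,4‑bis(benzyloxy)‑5‑bromophenyl]‑3‑[4‑(benzyloxy)phenyl]‑3‑hydroxypropan‑1‑one (racemic, not isolated) | O=C(CC(O)c1ccc(OCc2ccccc2)cc1)c1cc(Br)c(OCc2ccccc2)cc1OCc1ccccc1 | intermediate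
6 | (E)‑1‑[2,4‑bis(benzyloxy)‑5‑bromophenyl]‑3‑[4‑(benzyloxy)phenyl]prop‑2‑en‑1‑one | O=C(/C=C/c1ccc(OCc2ccccc2)cc1)c1cc(Br)c(OCc2ccccc2)cc1OCc1ccccc1 | intermediate
7 | 3‑bromo‑4‑hydroxybenzaldehyde | O=Cc1ccc(O)c(Br)c1 | starting material
8 | 4‑(benzyloxy)‑3‑bromobenzaldehyde | O=Cc1ccc(OCc2ccccc2)c(Br)c1 | intermediate
9 | 4‑(benzyloxy)‑3‑(4,4,5,5‑tetramethyl‑1,3,2‑dioxaborolan‑2‑yl)benzaldehyde | O=Cc1ccc(OCc2ccccc2)c(B2OC(C)(C)C(C)(C)O2)c1 | intermediate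
10 | 2',4',6‑tris(benzyloxy)‑5'‑[(E)‑3‑(4‑benzyloxyphenyl)prop‑2‑enoyl]biphenyl‑3‑carbaldehyde | O=Cc1ccc(OCc2ccccc2)c(-c2cc(C(=O)/C=C/c3ccc(OCc4ccccc4)cc3)c(OCc3ccccc3)cc2OCc2ccccc2)c1 | intermediate
11 | 1‑[2,4‑bis(benzyloxy)phenyl]‑3‑hydroxy‑3‑{2',4',6‑tris(benzyloxy)‑5'‑[(E)‑3‑(4‑benzyloxyphenyl)prop‑2‑enoyl]biphenyl‑3‑yl}propan‑1‑one (racemic, not isolated) | O=C(CC(O)c1ccc(OCc2ccccc2)c(-c2cc(C(=O)/C=C/c3ccc(OCc4ccccc4)cc3)c(OCc3ccccc3)cc2OCc2ccccc2)c1)c1ccc(OCc2ccccc2)cc1OCc1ccccc1 | intermediate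
12 | (E)‑1‑[2,4‑bis(benzyloxy)phenyl]‑3‑{2',4',6‑tris(benzyloxy)‑5'‑[(E)‑3‑(4‑benzyloxyphenyl)prop‑2‑enoyl]biphenyl‑3‑yl}prop‑2‑en‑1‑one | O=C(/C=C/c1ccc(OCc2ccccc2)c(-c2cc(C(=O)/C=C/c3ccc(OCc4ccccc4)cc3)c(OCc3ccccc3)cc2OCc2ccccc2)c1)c1ccc(OCc2ccccc2)cc1OCc1ccccc1 | intermediate
13 | 1‑(2,4‑dihydroxyphenyl)‑3‑{2',4',6‑trihydroxy‑5'‑[3‑(4‑hydroxyphenyl)propanoyl]biphenyl‑3‑yl}propan‑1‑one | O=C(CCc1ccc(O)c(-c2cc(C(=O)CCc3ccc(O)cc3)c(O)cc2O)c1)c1ccc(O)cc1O | target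

**Total step count:** 8.
**Longest linear sequence:** 6 steps (1 → 2 → 3 → 6 → 10 → 12 → 13).

**Three steps most likely to fail**

**Step 7.** The late condensation uses a poorly soluble aldehyde that already bears an enone, so the enolate could add in Michael fashion to that enone.
- The fallback sets out from 8 (together with 2) and comes back to the route at 12.
- The second condensation is moved to the small‑fragment stage. Compounds 8 and 2 are condensed (KOH, EtOH/THF, rt) through the aldol adduct 3‑[4‑(benzyloxy)‑3‑bromophenyl]‑1‑[2,4‑bis(benzyloxy)phenyl]‑3‑hydroxypropan‑1‑one F1 to the bromochalcone (E)‑3‑[4‑(benzyloxy)‑3‑bromophenyl]‑1‑[2,4‑bis(benzyloxy)phenyl]prop‑2‑en‑1‑one F2.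
- Miyaura borylation (B2pin2, PdCl2(dppf), KOAc, dioxane, 90 °C) then gives the chalcone boronate (E)‑3‑[4‑(benzyloxy)‑3‑(4,4,5,5‑tetramethyl‑1,3,2‑dioxaborolan‑2‑yl)phenyl]‑1‑[2,4‑bis(benzyloxy)phenyl]prop‑2‑en‑1‑one F3.
- This boronate is coupled with bromochalcone 6 (Pd(OAc)2/SPhos, K3PO4, toluene/H2O, 90 °C) to give 12 directly, so no enolate ever meets a preformed enone.

**Step 6.** Oxidative addition into the doubly alkoxy‑activated bromide may be slow, and the ortho‑alkoxy boronate may protodeboronate.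
- The fallback sets out from 6 and comes back at 10, with the roles of the two partners reversed.
- Compound 6 is borylated (B2pin2, PdCl2(dppf), KOAc, dioxane, 90 °C) to (E)‑1‑[2,4‑bis(benzyloxy)‑5‑(4,4,5,5‑tetramethyl‑1,3,2‑dioxaborolan‑2‑yl)phenyl]‑3‑[4‑(benzyloxy)phenyl]prop‑2‑en‑1‑one F4.
- This electron‑rich nucleophile is coupled with the less electron‑rich bromoaldehyde 8 (Pd(OAc)2/SPhos, K3PO4, toluene/H2O, 90 °C) to give 10.

**Step 8.** The aryl ketones may be over‑reduced, or the sixfold hydrogenolysis may stall.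
- The fallback sets out from 12 and comes back at 13, and it separates the two tasks.
- The alkenes alone are hydrogenated over sulfide‑poisoned catalyst (H2, Pd/C, Ph2S, THF/EtOAc, rt). This leaves benzyl ethers and aryl ketones untouched and gives 1‑[2,4‑bis(benzyloxy)phenyl]‑3‑{2',4',6‑tris(benzyloxy)‑5'‑[3‑(4‑benzyloxyphenyl)propanoyl]biphenyl‑3‑yl}propan‑1‑one F5.
- The benzyl ethers are then removed without any reduction by Lewis acid cleavage (BCl3, pentamethylbenzene as cation scavenger, CH2Cl2, −78 °C, then aqueous work‑up) to give 13.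

**Further compounds**
F1 | step 7 | 3‑[4‑(benzyloxy)‑3‑bromophenyl]‑1‑[2,4‑bis(benzyloxy)phenyl]‑3‑hydroxypropan‑1‑one (racemic, not isolated) | O=C(CC(O)c1ccc(OCc2ccccc2)c(Br)c1)c1ccc(OCc2ccccc2)cc1OCc1ccccc1
F2 | step 7 | (E)‑3‑[4‑(benzyloxy)‑3‑bromophenyl]‑1‑[2,4‑bis(benzyloxy)phenyl]prop‑2‑en‑1‑one | O=C(/C=C/c1ccc(OCc2ccccc2)c(Br)c1)c1ccc(OCc2ccccc2)cc1OCc1ccccc1
F3 | step 7 | (E)‑3‑[4‑(benzyloxy)‑3‑(4,4,5,5‑tetramethyl‑1,3,2‑dioxaborolan‑2‑yl)phenyl]‑1‑[2,4‑bis(benzyloxy)phenyl]prop‑2‑en‑1‑one | O=C(/C=C/c1ccc(OCc2ccccc2)c(B2OC(C)(C)C(C)(C)O2)c1)c1ccc(OCc2ccccc2)cc1OCc1ccccc1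
F4 | step 6 | (E)‑1‑[2,4‑bis(benzyloxy)‑5‑(4,4,5,5‑tetramethyl‑1,3,2‑dioxaborolan‑2‑yl)phenyl]‑3‑[4‑(benzyloxy)phenyl]prop‑2‑en‑1‑one | O=C(/C=C/c1ccc(OCc2ccccc2)cc1)c1cc(B2OC(C)(C)C(C)(C)O2)c(OCc2ccccc2)cc1OCc1ccccc1
F5 | step 8 | 1‑[2,4‑bis(benzyloxy)phenyl]‑3‑{2',4',6‑tris(benzyloxy)‑5'‑[3‑(4‑benzyloxyphenyl)propanoyl]biphenyl‑3‑yl}propan‑1‑one | O=C(CCc1ccc(OCc2ccccc2)c(-c2cc(C(=O)CCc3ccc(OCc4ccccc4)cc3)c(OCc3ccccc3)cc2OCc2ccccc2)c1)c1ccc(OCc2ccccc2)cc1OCc1ccccc1
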